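**Retrosynthetic overview**
- The strategy rests on ring A: a para-hydroquinone (C5–OH, C8–OH) with OMe at C7 and H at C6, fused through C4a–C8a to pyranone ring C. C5–C8 map onto the four carbons of a methoxycyclobutenedione, and C4a/C8a onto a pyranone C=C.
- The last disconnection is cleavage of three benzyl ethers (3-O, 3'-O, 5'-O) of a tribenzyl flavonol hydroquinone.
- Key disconnection: the C4a–C5 bond of ring A (retro 6π/4π ring expansion) leads to a 4-hydroxy-3-methoxy-4-(4-pyranon-2-yl)cyclobutenone; the C8–C8a bond then leads to a 6-metalated 2-aryl-3-benzyloxy-4-pyranone and methyl semisquarate (from dimethyl squarate).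
- Ring C comes from furan and 3,5-bis(benzyloxy)-4-methoxybenzaldehyde by Achmatowicz ring expansion, enone epoxidation and acid aromatisation.
- Ring order: ring B is purchased, ring C is built from furan, ring A is closed last.

Key step: step 13

Remark on the chemistry: the target is achiral. The carbinol and ring stereocentres of the intermediates are carried as racemates or diastereomer mixtures, since each is erased on aromatisation.

**Step 1**
Reactants: 1 methyl 3,5-dihydroxy-4-methoxybenzoate
Product: 2 methyl 3,5-bis(benzyloxy)-4-methoxybenzoate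
Conditions: BnBr (2.5 equiv), K2CO3, DMF, 60 °C
Reagents that add atoms: benzyl bromide, BrCc1ccccc1
Why: Williamson etherification of the two phenols flanking the methoxy group should proceed cleanly, the methyl ester and aryl methyl ether being inert to carbonate.

**Step 2**
Reactants: 2 methyl 3,5-bis(benzyloxy)-4-methoxybenzoate
Product: 3 [3,5-bis(benzyloxy)-4-methoxyphenyl]methanol
Conditions: LiAlH4, THF, 0 °C to rt; then H2O, aq. NaOH
Reagents that add atoms: none
Why: Hydride reduction of the ester to the primary benzylic alcohol leaves the benzyl and methyl aryl ethers untouched.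

**Step 3**
Reactants: 3 [3,5-bis(benzyloxy)-4-methoxyphenyl]methanol
Product: 4 3,5-bis(benzyloxy)-4-methoxybenzaldehyde
Conditions: MnO2 (activated, excess), CH2Cl2, rt
Reagents that add atoms: none
Why: Activated MnO2 oxidises benzylic alcohols selectively to aldehydes without over-oxidation.

**Step 4**
Reactants: 5 furan; 4 3,5-bis(benzyloxy)-4-methoxybenzaldehyde
Product: 7 [3,5-bis(benzyloxy)-4-methoxyphenyl](furan-2-yl)methanol (racemic), via 2-furyllithium 6 (not isolated)
Conditions: 5, n-BuLi, THF, −78 to 0 °C; then 4, −78 °C; sat. aq. NH4Cl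
Reagents that add atoms: none
Why: Alpha-lithiation of furan and 1,2-addition of the heteroaryllithium to the aldehyde should give the furyl carbinol; its new centre forms without control, which is acceptable because it is destroyed later.

**Step 5**
Reactants: 7 [3,5-bis(benzyloxy)-4-methoxyphenyl](furan-2-yl)methanol
Product: 8 2-[3,5-bis(benzyloxy)-4-methoxyphenyl]-6-hydroxy-2H-pyran-3(6H)-one (racemic diastereomer mixture)
Conditions: mCPBA (1.1 equiv), CH2Cl2, 0 °C
Reagents that add atoms: meta-chloroperbenzoic acid, OOC(=O)c1cccc(Cl)c1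
Why: Achmatowicz rearrangement: peracid oxidation of the furan, opening to the cis-enedione and closure of the carbinol oxygen onto the aldehyde give the pyranone lactol; a peracid is chosen over a bromine source to spare the electron-rich arene, and the anomeric centre forms as an inconsequential mixture.

**Step 6**
Reactants: 8 2-[3,5-bis(benzyloxy)-4-methoxyphenyl]-6-hydroxy-2H-pyran-3(6H)-one
Product: 9 2-[3,5-bis(benzyloxy)-4-methoxyphenyl]-6-methoxy-2H-pyran-3(6H)-one (diastereomer mixture)
Conditions: HC(OMe)3, BF3·OEt2 (cat.), Et2O, 0 °C to rt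
Reagents that add atoms: trimethyl orthoformate, COC(OC)OC
Why: Acid-catalysed glycosidation through the allylic oxocarbenium ion caps the lactol as its methyl acetal, so that the alkaline epoxidation is not complicated by ring-chain equilibration.

**Step 7**
Reactants: 9 2-[3,5-bis(benzyloxy)-4-methoxyphenyl]-6-methoxy-2H-pyran-3(6H)-one
Product: 10 4-[3,5-bis(benzyloxy)-4-methoxyphenyl]-2-methoxy-3,7-dioxabicyclo[4.1.0]heptan-5-one (the 4,5-epoxide of 9; diastereomer mixture)
Conditions: 30% aq. H2O2, NaOH (cat.), MeOH/THF, 0 °C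
Reagents that add atoms: hydrogen peroxide, OO
Why: Weitz–Scheffer nucleophilic epoxidation of the electron-poor enone raises the oxidation level at C4; facial selectivity is immaterial because both epoxide carbons become sp2 in the next step.

**Step 8**
Reactants: 10 4-[3,5-bis(benzyloxy)-4-methoxyphenyl]-2-methoxy-3,7-dioxabicyclo[4.1.0]heptan-5-one
Product: 11 2-[3,5-bis(benzyloxy)-4-methoxyphenyl]-3-hydroxy-4H-pyran-4-one
Conditions: 1 M aq. H2SO4/1,4-dioxane, 90 °C
Reagents that add atoms: none
Why: Acid-mediated isomerisation of the keto-epoxide to the 3,4-diketone, beta-elimination of methanol from C6 and enolisation towards C2 should give the 3-hydroxy-4-pyranone, as in the maltol-type conversion of furyl carbinols.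

**Step 9**
Reactants: 11 2-[3,5-bis(benzyloxy)-4-methoxyphenyl]-3-hydroxy-4H-pyran-4-one
Product: 12 3-(benzyloxy)-2-[3,5-bis(benzyloxy)-4-methoxyphenyl]-4H-pyran-4-one
Conditions: BnBr (1.2 equiv), K2CO3, DMF, rt
Reagents that add atoms: benzyl bromide, BrCc1ccccc1
Why: Williamson O-benzylation of the acidic enolic 3-hydroxyl removes the only acidic proton before the metalation step.

**Step 10**
Reactants: 13 dimethyl squarate (3,4-dimethoxycyclobut-3-ene-1,2-dione)
Product: 14 4-hydroxy-2,3-dimethoxycyclobut-2-en-1-one (racemic)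
Conditions: LiAlH(OtBu)3 (1.05 equiv), THF, −20 °C; cold dilute aq. HCl work-up
Reagents that add atoms: none
Why: The hindered hydride reduces one of the two equivalent carbonyls and stops there, because the remaining carbonyl is a deactivated vinylogous ester.

**Step 11**
Reactants: 14 4-hydroxy-2,3-dimethoxycyclobut-2-en-1-one
Product: 15 3-methoxycyclobut-3-ene-1,2-dione (methyl semisquarate)
Conditions: conc. aq. HCl (cat.), CH2Cl2, rt; used at once
Reagents that add atoms: none
Why: Acid-promoted ionisation of the allylic hydroxyl, return of water at the methoxy-bearing C2 and loss of methanol effect a 1,3-carbonyl transposition to the semisquarate, which is used fresh because it is sensitive.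

**Step 12**
Reactants: 12 3-(benzyloxy)-2-[3,5-bis(benzyloxy)-4-methoxyphenyl]-4H-pyran-4-one; 15 3-methoxycyclobut-3-ene-1,2-dione
Product: 17 4-{5-(benzyloxy)-6-[3,5-bis(benzyloxy)-4-methoxyphenyl]-4-oxo-4H-pyran-2-yl}-4-hydroxy-3-methoxycyclobut-2-en-1-one (racemic), via 6-lithiopyranone 16 (not isolated)
Conditions: 2,2,6,6-tetramethylpiperidine, n-BuLi, THF, 0 °C (gives LiTMP); 12, −78 °C, 20 min; cannulated into 15 (1.3 equiv), THF, −78 °C; sat. aq. NH4Cl; crude product kept free of acid
Reagents that add atoms: none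
Why: The hindered amide removes the vinylic C6–H next to the ring oxygen (metalation alpha to oxygen, as known for chromones and 4-pyranones), and the vinyllithium adds 1,2 to the more electrophilic ketone carbonyl of 15 (the one on the methoxy-bearing carbon, not the vinylogous ester carbonyl), giving the racemic carbinol with OMe next to the future C8.

**Step 13**
Reactants: 17 4-{5-(benzyloxy)-6-[3,5-bis(benzyloxy)-4-methoxyphenyl]-4-oxo-4H-pyran-2-yl}-4-hydroxy-3-methoxycyclobut-2-en-1-one
Product: 20 3-(benzyloxy)-2-[3,5-bis(benzyloxy)-4-methoxyphenyl]-5,8-dihydroxy-7-methoxy-4H-chromen-4-one, via dienylketene 18 (not isolated), via cyclohexadienone 19 (not isolated)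
Conditions: degassed p-xylene (0.01 M), 138 °C, Ar; then aq. Na2S2O4 wash
Reagents that add atoms: none
Why: Proposed new method: heating 17 should trigger conrotatory 4π opening of the cyclobutenone, breaking the C(=O)–C(OH) bond with the hydroxyl rotating outward, so that (Z)-dienylketene 18 holds the pyranonyl arm beside the ketene; 6π electrocyclisation then joins the ketene carbon to pyranone C5, and enolisation of dienone 19 gives hydroquinone 20. The closest known reaction type is the Moore rearrangement of 4-aryl-, 4-heteroaryl- and 4-alkenyl-4-hydroxycyclobutenones to hydroquinones and quinones, here extended to a 4-oxo-4H-pyran-2-yl arm. Ring A is the only ring closed, by a thermal disrotatory 6π electrocyclisation that forms the C4a–C5 bond and completes the chromone bicycle. The one sp3 centre of 19 (C4a) is transient, so no stereocentre has to be controlled. The step needs the arm to rotate inward and a single site of closure: the donor hydroxyl prefers outward rotation, the pyranone offers only C5 next to the attachment carbon, and the electrophilic ketene carbon is matched with the nucleophilic alpha-carbon of the vinylogous ester. The placement of 5-OH, 6-H, 7-OMe and 8-OH is inherited from the connectivity of 17, and the product is favoured by aromatisation and the 5-OH to C4=O hydrogen bond.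

**Step 14**
Reactants: 20 3-(benzyloxy)-2-[3,5-bis(benzyloxy)-4-methoxyphenyl]-5,8-dihydroxy-7-methoxy-4H-chromen-4-one
Product: 21 2-(3,5-dihydroxy-4-methoxyphenyl)-3,5,8-trihydroxy-7-methoxy-4H-chromen-4-one (target CNP0241578.0)
Conditions: H2 (1 atm), Pd/C (10 wt%), THF/MeOH, rt, degassed solvents; filtered under Ar
Reagents that add atoms: none
Why: Hydrogenolysis should remove the three benzyl ethers while the tetrasubstituted C2=C3 bond and the aryl methyl ethers persist; exclusion of air protects the hydroquinone.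

**Compound list**
1 | methyl 3,5-dihydroxy-4-methoxybenzoate | COC(=O)c1cc(O)c(OC)c(O)c1 | starting material
2 | methyl 3,5-bis(benzyloxy)-4-methoxybenzoate | COC(=O)c1cc(OCc2ccccc2)c(OC)c(OCc2ccccc2)c1 | intermediate
3 | [3,5-bis(benzyloxy)-4-methoxyphenyl]methanol | OCc1cc(OCc2ccccc2)c(OC)c(OCc2ccccc2)c1 | intermediate
4 | 3,5-bis(benzyloxy)-4-methoxybenzaldehyde | O=Cc1cc(OCc2ccccc2)c(OC)c(OCc2ccccc2)c1 | intermediate
5 | furan | c1ccoc1 | starting material
6 | 2-furyllithium | [Li]c1ccco1 | intermediate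
7 | [3,5-bis(benzyloxy)-4-methoxyphenyl](furan-2-yl)methanol, racemic | OC(c1ccco1)c1cc(OCc2ccccc2)c(OC)c(OCc2ccccc2)c1 | intermediate
8 | 2-[3,5-bis(benzyloxy)-4-methoxyphenyl]-6-hydroxy-2H-pyran-3(6H)-one, diastereomer mixture | O=C1C=CC(O)OC1c1cc(OCc2ccccc2)c(OC)c(OCc2ccccc2)c1 | intermediate
9 | 2-[3,5-bis(benzyloxy)-4-methoxyphenyl]-6-methoxy-2H-pyran-3(6H)-one, diastereomer mixture | COC1C=CC(=O)C(c2cc(OCc3ccccc3)c(OC)c(OCc3ccccc3)c2)O1 | intermediate
10 | 4-[3,5-bis(benzyloxy)-4-methoxyphenyl]-2-methoxy-3,7-dioxabicyclo[4.1.0]heptan-5-one, diastereomer mixture | COC1OC(c2cc(OCc3ccccc3)c(OC)c(OCc3ccccc3)c2)C(=O)C2OC12 | intermediate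
11 | 2-[3,5-bis(benzyloxy)-4-methoxyphenyl]-3-hydroxy-4H-pyran-4-one | O=c1ccoc(-c2cc(OCc3ccccc3)c(OC)c(OCc3ccccc3)c2)c1O | intermediate
12 | 3-(benzyloxy)-2-[3,5-bis(benzyloxy)-4-methoxyphenyl]-4H-pyran-4-one | O=c1ccoc(-c2cc(OCc3ccccc3)c(OC)c(OCc3ccccc3)c2)c1OCc1ccccc1 | intermediate
13 | dimethyl squarate | COC1=C(OC)C(=O)C1=O | starting material
14 | 4-hydroxy-2,3-dimethoxycyclobut-2-en-1-one, racemic | COC1=C(OC)C(=O)C1O | intermediate
15 | 3-methoxycyclobut-3-ene-1,2-dione (methyl semisquarate) | COC1=CC(=O)C1=O | intermediate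
16 | 3-(benzyloxy)-2-[3,5-bis(benzyloxy)-4-methoxyphenyl]-6-lithio-4H-pyran-4-one | [Li]c1cc(=O)c(OCc2ccccc2)c(-c2cc(OCc3ccccc3)c(OC)c(OCc3ccccc3)c2)o1 | intermediate
17 | 4-{5-(benzyloxy)-6-[3,5-bis(benzyloxy)-4-methoxyphenyl]-4-oxo-4H-pyran-2-yl}-4-hydroxy-3-methoxycyclobut-2-en-1-one, racemic | COC1=CC(=O)C1(O)c1cc(=O)c(OCc2ccccc2)c(-c2cc(OCc3ccccc3)c(OC)c(OCc3ccccc3)c2)o1 | intermediate
18 | (Z)-4-{5-(benzyloxy)-6-[3,5-bis(benzyloxy)-4-methoxyphenyl]-4-oxo-4H-pyran-2-yl}-4-hydroxy-3-methoxybuta-1,3-dien-1-one (dienylketene) | O=C=C/C(OC)=C(/O)c1cc(=O)c(OCc2ccccc2)c(-c2cc(OCc3ccccc3)c(OC)c(OCc3ccccc3)c2)o1 | intermediate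
19 | 3-(benzyloxy)-2-[3,5-bis(benzyloxy)-4-methoxyphenyl]-8-hydroxy-7-methoxy-4aH-chromene-4,5-dione, racemic | COC1=CC(=O)C2C(=O)C(OCc3ccccc3)=C(c3cc(OCc4ccccc4)c(OC)c(OCc4ccccc4)c3)OC2=C1O | intermediate
20 | 3-(benzyloxy)-2-[3,5-bis(benzyloxy)-4-methoxyphenyl]-5,8-dihydroxy-7-methoxy-4H-chromen-4-one | COc1cc(O)c2c(=O)c(OCc3ccccc3)c(-c3cc(OCc4ccccc4)c(OC)c(OCc4ccccc4)c3)oc2c1O | intermediate
21 | 2-(3,5-dihydroxy-4-methoxyphenyl)-3,5,8-trihydroxy-7-methoxy-4H-chromen-4-one | COc1cc(O)c2c(=O)c(O)c(-c3cc(O)c(OC)c(O)c3)oc2c1O | target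

**Step count**
Total steps: 14. Longest linear sequence: 12 steps (steps 1 to 9, then 12, 13 and 14); the squarate branch (steps 10 and 11) joins at step 12.

**Steps most likely to fail**

1. Step 13. The dienylketene may be diverted before 6π closure: some inward rotation of the hydroxyl would lead to lactonisation, the ketene may oligomerise, or the closure onto the cross-conjugated pyranone may be too slow at temperatures the benzyl ethers tolerate.
   Fallback by known flavonoid chemistry, setting out from ester 2 and rejoining at 20: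
   - Saponification (LiOH, THF/MeOH/H2O) would give 3,5-bis(benzyloxy)-4-methoxybenzoic acid F1, which DCC (0.5 equiv, CH2Cl2) would dehydrate to 3,5-bis(benzyloxy)-4-methoxybenzoic anhydride F2.
   - Hoesch acylation of phloroglucinol with benzyloxyacetonitrile (ZnCl2, HCl, Et2O; then hot water) would give 2-(benzyloxy)-1-(2,4,6-trihydroxyphenyl)ethan-1-one F3.
   - Allan–Robinson condensation of F3 with F2 (Et3N, 160 °C; then aq. KOH/EtOH to cleave the O-aroyl esters) should give 3-(benzyloxy)-2-[3,5-bis(benzyloxy)-4-methoxyphenyl]-5,7-dihydroxy-4H-chromen-4-one F4.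
   - Selective methylation of the non-chelated 7-hydroxyl (Me2SO4, 1 equiv, K2CO3, acetone) should give 3-(benzyloxy)-2-[3,5-bis(benzyloxy)-4-methoxyphenyl]-5-hydroxy-7-methoxy-4H-chromen-4-one F5.
   - Elbs persulfate oxidation para to the 5-hydroxyl (K2S2O8, aq. KOH/pyridine) should give potassium 3-(benzyloxy)-2-[3,5-bis(benzyloxy)-4-methoxyphenyl]-5-hydroxy-7-methoxy-4-oxo-4H-chromen-8-yl sulfate F6, and hydrolysis (dilute aq. HCl, Na2SO3, 80 °C) gives 20.

2. Step 12. Deprotonation may occur at sites other than C6 (C5–H or a benzylic OCH2), the 6-lithio species may fragment before it is trapped, or residual amide may attack 15.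
   Fallback setting out from 12 and rejoining at 17:
   - Magnesiation with TMPMgCl·LiCl (THF, −20 °C) would give 3-(benzyloxy)-2-[3,5-bis(benzyloxy)-4-methoxyphenyl]-6-(chloromagnesio)-4H-pyran-4-one F7.
   - Iodolysis (I2) would give 3-(benzyloxy)-2-[3,5-bis(benzyloxy)-4-methoxyphenyl]-6-iodo-4H-pyran-4-one F8, which is isolated so that the site of metalation is secured.
   - Iodine–magnesium exchange on F8 (iPrMgCl·LiCl, THF, −40 °C) regenerates F7 free of amine; addition to 15 in the presence of LaCl3·2LiCl should then give 17.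

3. Step 8. Acid opening of the keto-epoxide may be diverted into ring contraction to 2-acyl-3-hydroxyfuran-type products, or into glycoside hydrolysis and ring opening, instead of aromatisation.
   Fallback setting out from enone 9 and rejoining at 11:
   - Catalytic dihydroxylation (OsO4 cat., N-methylmorpholine N-oxide, acetone/H2O) would give 2-[3,5-bis(benzyloxy)-4-methoxyphenyl]-4,5-dihydroxy-6-methoxytetrahydro-2H-pyran-3-one F9.
   - Acid-promoted loss of water and methanol (TsOH, toluene, 80 °C) should give 11 by the double elimination known from the conversion of glycosuloses into 3-hydroxy-4-pyranones.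

**Further compounds**
F1 | step 13 | 3,5-bis(benzyloxy)-4-methoxybenzoic acid | OC(=O)c1cc(OCc2ccccc2)c(OC)c(OCc2ccccc2)c1
F2 | step 13 | 3,5-bis(benzyloxy)-4-methoxybenzoic anhydride | O=C(OC(=O)c1cc(OCc2ccccc2)c(OC)c(OCc2ccccc2)c1)c1cc(OCc2ccccc2)c(OC)c(OCc2ccccc2)c1
F3 | step 13 | 2-(benzyloxy)-1-(2,4,6-trihydroxyphenyl)ethan-1-one | O=C(COCc1ccccc1)c1c(O)cc(O)cc1O
F4 | step 13 | 3-(benzyloxy)-2-[3,5-bis(benzyloxy)-4-methoxyphenyl]-5,7-dihydroxy-4H-chromen-4-one | Oc1cc(O)c2c(=O)c(OCc3ccccc3)c(-c3cc(OCc4ccccc4)c(OC)c(OCc4ccccc4)c3)oc2c1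
F5 | step 13 | 3-(benzyloxy)-2-[3,5-bis(benzyloxy)-4-methoxyphenyl]-5-hydroxy-7-methoxy-4H-chromen-4-one | COc1cc(O)c2c(=O)c(OCc3ccccc3)c(-c3cc(OCc4ccccc4)c(OC)c(OCc4ccccc4)c3)oc2c1
F6 | step 13 | potassium 3-(benzyloxy)-2-[3,5-bis(benzyloxy)-4-methoxyphenyl]-5-hydroxy-7-methoxy-4-oxo-4H-chromen-8-yl sulfate | COc1cc(O)c2c(=O)c(OCc3ccccc3)c(-c3cc(OCc4ccccc4)c(OC)c(OCc4ccccc4)c3)oc2c1OS(=O)(=O)[O-].[K+]
F7 | step 12 | 3-(benzyloxy)-2-[3,5-bis(benzyloxy)-4-methoxyphenyl]-6-(chloromagnesio)-4H-pyran-4-one | Cl[Mg]c1cc(=O)c(OCc2ccccc2)c(-c2cc(OCc3ccccc3)c(OC)c(OCc3ccccc3)c2)o1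
F8 | step 12 | 3-(benzyloxy)-2-[3,5-bis(benzyloxy)-4-methoxyphenyl]-6-iodo-4H-pyran-4-one | Ic1cc(=O)c(OCc2ccccc2)c(-c2cc(OCc3ccccc3)c(OC)c(OCc3ccccc3)c2)o1
F9 | step 8 | 2-[3,5-bis(benzyloxy)-4-methoxyphenyl]-4,5-dihydroxy-6-methoxytetrahydro-2H-pyran-3-one, diastereomer mixture | COC1OC(c2cc(OCc3ccccc3)c(OC)c(OCc3ccccc3)c2)C(=O)C(O)C1O
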